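**Retrosynthetic overview**

The route rests on ring A: a benzene with para oxygens on C5 and C8, the 3-hydroxy-3-methylbutyl chain on C6 beside the C5 hydroxyl and hydrogen on C7, which is the pattern a terminal alkyne leaves in a chromium carbene benzannulation.
Key disconnection C8–C7, C6–C5 and C5–C4a: ring A is closed last onto a finished ring C, from a (4-pyranon-2-yl)methoxycarbene Cr(CO)5 complex (carbene carbon becomes C8, one CO becomes C5, pyranone C2=C3 becomes C8a=C4a) and 2-methylhex-5-yn-2-ol (C6, C7).
The carbene comes from the pyranone-2-carbonyl chloride and Na2Cr(CO)5; the C3–C1' bond comes from Suzuki coupling of a comenate triflate (ring C, from kojic acid) with a chromenyl boronate (ring B with its dimethylpyran ring D).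
Ring order: ring C is bought; ring D is made on ring B from a 6-bromocoumarin and MeMgBr; biaryl coupling; ring A by benzannulation; then C8–OMe to C8–OH through the 5,8-quinone and removal of the MOM group.

Key step: step 12

Assumption: the target has no stereocentre, so none has to be set; the only stereo-element on the way is the Z alkene of the non-isolated diol 10, inherited from the coumarin. The hindered tertiary alcohol of the alkyne is carried unprotected.

**Route**

Step 1
Reactants: 1 kojic acid
Product: 2 comenic acid (5-hydroxy-4-oxo-4H-pyran-2-carboxylic acid)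
Conditions: O2 (1 atm), Pd/C (cat.), aq NaOH (pH 9), 60 °C; then HCl
Reagents that add atoms: water, O
Why: Heyns-type aerobic dehydrogenation of the primary alcohol on palladium metal in weakly basic water runs through the aldehyde hydrate to the carboxylate (the new oxygen comes from water, O2 only accepts hydrogen), the known way from kojic acid to comenic acid, and should leave the enolic hydroxyl and the pyranone ring alone.

Step 2
Reactants: 2 comenic acid
Product: 3 methyl 5-hydroxy-4-oxo-4H-pyran-2-carboxylate
Conditions: MeOH, H2SO4 (cat.), reflux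
Reagents that add atoms: methanol, CO
Why: Fischer esterification of the carboxylic acid in excess methanol, in which the enolic hydroxyl does not take part.

Step 3
Reactants: 3 methyl 5-hydroxy-4-oxo-4H-pyran-2-carboxylate
Product: 4 methyl 4-oxo-5-(trifluoromethylsulfonyloxy)-4H-pyran-2-carboxylate
Conditions: Tf2O, pyridine, CH2Cl2, −20 to 0 °C
Reagents that add atoms: trifluoromethanesulfonic anhydride, O=S(=O)(OS(=O)(=O)C(F)(F)F)C(F)(F)F
Why: O-sulfonylation of the acidic enolic hydroxyl (enol triflate formation), as known for 3-hydroxy-4-pyranones of the kojic acid and maltol type.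

Step 4
Reactants: 5 4-bromoresorcinol; 6 (±)-malic acid
Product: 8 6-bromo-7-hydroxy-2H-chromen-2-one, via formylacetic acid 7 (not isolated)
Conditions: conc. H2SO4, 110 °C
Reagents that add atoms: none
Why: von Pechmann condensation, in which malic acid loses CO and water to give formylacetic acid, which attacks C6 of the resorcinol (para to one hydroxyl and ortho to the other, the only such position left by the bromine) and lactonises, so the bromine ends at C6 of the coumarin without ambiguity.

Step 5
Reactants: 8 6-bromo-7-hydroxy-2H-chromen-2-one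
Product: 9 6-bromo-7-(methoxymethoxy)-2H-chromen-2-one
Conditions: MOMCl, iPr2NEt, CH2Cl2, 0 °C to rt
Reagents that add atoms: chloromethyl methyl ether, COCCl
Why: O-alkylation of the phenol with the α-chloro ether gives the MOM acetal, which removes the acidic proton before the Grignard step and later flanks the boronate.

Step 6
Reactants: 9 6-bromo-7-(methoxymethoxy)-2H-chromen-2-one
Product: 11 6-bromo-7-(methoxymethoxy)-2,2-dimethyl-2H-chromene, via Z-allylic diol 10 (not isolated)
Conditions: MeMgBr (3 equiv), THF, 0 °C to rt; aq NH4Cl; then AcOH (cat.), toluene, 50 °C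
Reagents that add atoms: methylmagnesium bromide, C[Mg]Br
Why: Double 1,2-addition of the Grignard reagent to the lactone gives diol 10, whose Z geometry is inherited from the cis C3=C4 bond of the coumarin, and mild acid ionises the activated tertiary allylic alcohol so that the phenol closes the 2,2-dimethyl-2H-chromene (classical coumarin-to-chromene conversion), the aryl bromide and the MOM ether being inert to MeMgBr.

Step 7
Reactants: 11 6-bromo-7-(methoxymethoxy)-2,2-dimethyl-2H-chromene
Product: 13 2-[7-(methoxymethoxy)-2,2-dimethyl-2H-chromen-6-yl]-4,4,5,5-tetramethyl-1,3,2-dioxaborolane, via 6-lithiochromene 12 (not isolated)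
Conditions: n-BuLi, THF, −78 °C; then iPrOBpin, −78 °C to rt
Reagents that add atoms: 2-isopropoxy-4,4,5,5-tetramethyl-1,3,2-dioxaborolane, CC(C)OB1OC(C)(C)C(C)(C)O1
Why: Bromine–lithium exchange is faster than any deprotonation at −78 °C, the ortho MOM oxygen stabilises aryllithium 12, and the borate traps it as the pinacol boronate.

Step 8
Reactants: 4 methyl 4-oxo-5-(trifluoromethylsulfonyloxy)-4H-pyran-2-carboxylate; 13 chromenyl pinacol boronate
Product: 14 methyl 5-[7-(methoxymethoxy)-2,2-dimethyl-2H-chromen-6-yl]-4-oxo-4H-pyran-2-carboxylate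
Conditions: Pd(PPh3)4 (5 mol %), K3PO4, 1,4-dioxane/H2O, 80 °C
Reagents that add atoms: none
Why: Suzuki–Miyaura coupling, in which zerovalent palladium inserts readily into the electron-poor enol triflate and the phosphate-activated boronate transfers the aryl group, a coupling known for triflates of 3-hydroxy-4-pyranones.

Step 9
Reactants: 14 methyl 5-aryl-4-oxo-4H-pyran-2-carboxylate
Product: 15 5-[7-(methoxymethoxy)-2,2-dimethyl-2H-chromen-6-yl]-4-oxo-4H-pyran-2-carboxylic acid
Conditions: LiOH·H2O, THF/H2O, 0 °C; then 1 M HCl to pH 3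
Reagents that add atoms: lithium hydroxide, [Li+].[OH-]
Why: Saponification of this activated heteroaryl ester should be fast at 0 °C, so that hydroxide addition at the unsubstituted C6 of the pyranone does not compete, and brief cold acidification to pH 3 leaves the MOM ether intact.

Step 10
Reactants: 15 5-aryl-4-oxo-4H-pyran-2-carboxylic acid
Product: 16 5-[7-(methoxymethoxy)-2,2-dimethyl-2H-chromen-6-yl]-4-oxo-4H-pyran-2-carbonyl chloride
Conditions: 1-chloro-N,N,2-trimethylprop-1-en-1-amine, CH2Cl2, 0 °C to rt
Reagents that add atoms: 1-chloro-N,N,2-trimethylprop-1-en-1-amine, CC(C)=C(Cl)N(C)C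
Why: The α-chloroenamine (Ghosez reagent) turns the acid into the acid chloride under neutral conditions with an amide as the only by-product, so no HCl reaches the MOM ether or the chromene.

Step 11
Reactants: 16 pyranone-2-carbonyl chloride; 17 chromium hexacarbonyl
Product: 20 pentacarbonyl{methoxy[5-(7-methoxymethoxy-2,2-dimethyl-2H-chromen-6-yl)-4-oxo-4H-pyran-2-yl]carbene}chromium, via disodium pentacarbonylchromate 18 (not isolated), via sodium acyl chromate 19 (not isolated)
Conditions: 17, sodium naphthalenide (2 equiv), THF, −78 °C; add 16 slowly, −78 to 0 °C; then Me3OBF4, CH2Cl2, 0 °C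
Reagents that add atoms: trimethyloxonium tetrafluoroborate, C[O+](C)C.F[B-](F)(F)F
Why: Two-electron reduction of Cr(CO)6 gives dianion 18, its acylation by the acid chloride gives acyl chromate 19 and O-methylation with the oxonium salt gives the Fischer carbene (the standard acid chloride route to alkoxycarbene complexes), the acylate oxygen being far more nucleophilic than the pyranone carbonyl so that one equivalent of methylating agent should spare ring C.

Step 12
Reactants: 20 pyranonyl methoxycarbene chromium complex; 21 2-methylhex-5-yn-2-ol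
Product: 22 5-hydroxy-6-(3-hydroxy-3-methylbutyl)-8-methoxy-3-[7-(methoxymethoxy)-2,2-dimethyl-2H-chromen-6-yl]-4H-chromen-4-one
Conditions: 21 (2 equiv), THF (degassed, 0.05 M), 50 °C; then air, rt
Reagents that add atoms: none
Why: Thermal loss of one cis CO from 20 lets alkyne 21 coordinate and insert to a vinylcarbene whose unsubstituted alkyne carbon is bonded to the former carbene carbon (C8–C7), CO insertion gives the chromium-bound dienylketene (C6–C5), and 6π-electrocyclisation of this ketene onto pyranone C3 (C5–C4a) followed by enolisation gives the 4-methoxyphenol. This is a Dötz benzannulation, and the closest known cases are 2-furyl, cyclohexenyl and dihydropyran-2-yl (cyclic α-alkoxyvinyl) methoxycarbene complexes reacting with terminal alkynes. Ring A is closed in the electrocyclic 6π mode from carbene carbon plus C8a=C4a, the two alkyne carbons and one CO, and no stereocentre is created. The step needs regioselective insertion (chain on C6 next to the CO-derived C5, hydrogen on C7), which the steric difference between the hydrogen and alkyl ends of a terminal alkyne secures. It also needs CO insertion and six-ring closure to outrun furan, cyclobutenone and five-ring products, which chromium, an alkenyl-type carbene, an ethereal solvent and moderate temperature favour; the closure is helped because pyranone C3 is the nucleophilic α-carbon of a vinylogous ester and the product gains aromaticity and the C5–OH to C4=O hydrogen bond. The hindered tertiary alcohol, the MOM ether and the chromene alkene are not expected to intervene at 50 °C.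

Step 13
Reactants: 22 8-methoxy-5-hydroxy isoflavone
Product: 23 6-(3-hydroxy-3-methylbutyl)-3-[7-(methoxymethoxy)-2,2-dimethyl-2H-chromen-6-yl]-4H-chromene-4,5,8-trione
Conditions: PhI(OAc)2, MeCN/H2O (2:1), 0 °C
Reagents that add atoms: water, O
Why: Oxidative demethylation, in which trivalent iodine oxidises the 4-methoxyphenol to a phenoxonium ion, water adds at C8 para to the hydroxyl and the hemiketal loses methanol to give the p-quinone, while the MOM-capped ring B has no free phenol to be attacked.

Step 14
Reactants: 23 isoflavone-5,8-quinone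
Product: 24 5,8-dihydroxy-6-(3-hydroxy-3-methylbutyl)-3-[7-(methoxymethoxy)-2,2-dimethyl-2H-chromen-6-yl]-4H-chromen-4-one
Conditions: Na2S2O4, EtOAc/H2O, rt
Reagents that add atoms: none
Why: Dithionite reduces the quinone to the hydroquinone by two-electron transfer in a two-phase system and does not touch the chromone or chromene double bonds.

Step 15
Reactants: 24 MOM-protected hydroquinone
Product: 25 target
Conditions: 2 M HCl, MeOH/THF, 40 °C, argon
Reagents that add atoms: none
Why: Acid-catalysed methanolysis of the aryl methoxymethyl acetal frees the 2'-hydroxyl, dilute acid at 40 °C being too weak to ionise the tertiary alcohol (chroman closure onto the C5 hydroxyl) or to open the dimethylchromene, and exclusion of air keeps the hydroquinone from reoxidising.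

**Compound list**

1 | kojic acid | OCc1cc(=O)c(O)co1 | starting material
2 | comenic acid | O=C(O)c1cc(=O)c(O)co1 | intermediate
3 | methyl 5-hydroxy-4-oxo-4H-pyran-2-carboxylate | COC(=O)c1cc(=O)c(O)co1 | intermediate
4 | methyl 4-oxo-5-(trifluoromethylsulfonyloxy)-4H-pyran-2-carboxylate | COC(=O)c1cc(=O)c(OS(=O)(=O)C(F)(F)F)co1 | intermediate
5 | 4-bromoresorcinol | Oc1ccc(Br)c(O)c1 | starting material
6 | (±)-malic acid | OC(CC(=O)O)C(=O)O | starting material
7 | formylacetic acid (3-oxopropanoic acid) | O=CCC(=O)O | intermediate (not isolated)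
8 | 6-bromo-7-hydroxy-2H-chromen-2-one | O=c1ccc2cc(Br)c(O)cc2o1 | intermediate
9 | 6-bromo-7-(methoxymethoxy)-2H-chromen-2-one | COCOc1cc2oc(=O)ccc2cc1Br | intermediate
10 | 4-bromo-2-[(1Z)-3-hydroxy-3-methylbut-1-en-1-yl]-5-(methoxymethoxy)phenol | CC(C)(O)/C=C\c1cc(Br)c(OCOC)cc1O | intermediate (not isolated)
11 | 6-bromo-7-(methoxymethoxy)-2,2-dimethyl-2H-chromene | COCOc1cc2c(cc1Br)C=CC(C)(C)O2 | intermediate
12 | [7-(methoxymethoxy)-2,2-dimethyl-2H-chromen-6-yl]lithium | [Li]c1cc2c(cc1OCOC)OC(C)(C)C=C2 | intermediate (not isolated)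
13 | 2-[7-(methoxymethoxy)-2,2-dimethyl-2H-chromen-6-yl]-4,4,5,5-tetramethyl-1,3,2-dioxaborolane | COCOc1cc2c(cc1B1OC(C)(C)C(C)(C)O1)C=CC(C)(C)O2 | intermediate
14 | methyl 5-[7-(methoxymethoxy)-2,2-dimethyl-2H-chromen-6-yl]-4-oxo-4H-pyran-2-carboxylate | COC(=O)c1cc(=O)c(-c2cc3c(cc2OCOC)OC(C)(C)C=C3)co1 | intermediate
15 | 5-[7-(methoxymethoxy)-2,2-dimethyl-2H-chromen-6-yl]-4-oxo-4H-pyran-2-carboxylic acid | O=C(O)c1cc(=O)c(-c2cc3c(cc2OCOC)OC(C)(C)C=C3)co1 | intermediate
16 | 5-[7-(methoxymethoxy)-2,2-dimethyl-2H-chromen-6-yl]-4-oxo-4H-pyran-2-carbonyl chloride | O=C(Cl)c1cc(=O)c(-c2cc3c(cc2OCOC)OC(C)(C)C=C3)co1 | intermediate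
17 | chromium hexacarbonyl | O=C=[Cr](=C=O)(=C=O)(=C=O)(=C=O)=C=O | starting material
18 | disodium pentacarbonylchromate | [Na+].[Na+].O=C=[Cr-2](=C=O)(=C=O)(=C=O)=C=O | intermediate (not isolated)
19 | sodium pentacarbonyl[(5-aryl-4-oxo-4H-pyran-2-yl)oxidomethylidene]chromate (acyl chromate) | [Na+].[O-]C(=[Cr](=C=O)(=C=O)(=C=O)(=C=O)=C=O)c1cc(=O)c(-c2cc3c(cc2OCOC)OC(C)(C)C=C3)co1 | intermediate (not isolated)
20 | pentacarbonyl{methoxy[5-(7-methoxymethoxy-2,2-dimethyl-2H-chromen-6-yl)-4-oxo-4H-pyran-2-yl]carbene}chromium | COC(=[Cr](=C=O)(=C=O)(=C=O)(=C=O)=C=O)c1cc(=O)c(-c2cc3c(cc2OCOC)OC(C)(C)C=C3)co1 | intermediate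
21 | 2-methylhex-5-yn-2-ol | C#CCCC(C)(C)O | starting material
22 | 5-hydroxy-6-(3-hydroxy-3-methylbutyl)-8-methoxy-3-[7-(methoxymethoxy)-2,2-dimethyl-2H-chromen-6-yl]-4H-chromen-4-one | COc1cc(CCC(C)(C)O)c(O)c2c(=O)c(-c3cc4c(cc3OCOC)OC(C)(C)C=C4)coc12 | intermediate
23 | 6-(3-hydroxy-3-methylbutyl)-3-[7-(methoxymethoxy)-2,2-dimethyl-2H-chromen-6-yl]-4H-chromene-4,5,8-trione | CC(C)(O)CCC1=CC(=O)C2=C(C1=O)C(=O)C(=CO2)c1cc3C=CC(C)(C)Oc3cc1OCOC | intermediate
24 | 5,8-dihydroxy-6-(3-hydroxy-3-methylbutyl)-3-[7-(methoxymethoxy)-2,2-dimethyl-2H-chromen-6-yl]-4H-chromen-4-one | CC(C)(O)CCc1cc(O)c2occ(-c3cc4c(cc3OCOC)OC(C)(C)C=C4)c(=O)c2c1O | intermediate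
25 | target | CC(C)(O)CCc1cc(O)c2occ(-c3cc4c(cc3O)OC(C)(C)C=C4)c(=O)c2c1O | target

**Step count**

Total steps: 15. Longest linear sequence: 12 steps (steps 4 to 15, from 4-bromoresorcinol 5).

**Steps most likely to fail**

1. Step 12 (benzannulation). The alkyne-inserted vinylcarbene or its ketene may fail to electrocyclise onto the electron-poor pyranone C3, so that furan, cyclobutenone or alkyne oligomer pathways take over, or the insertion may lose its regiochemical bias. The fallback drops chromium and assembles the isoflavone by cross-coupling. It sets out from boronate 13 and bought 2,5-dimethoxyphenol and comes back at 22. NBS brominates the phenol para to the hydroxyl to give 4-bromo-2,5-dimethoxyphenol F1. Acetic acid with BF3·OEt2 acetylates the single free ortho position to give 1-(3-bromo-6-hydroxy-2,5-dimethoxyphenyl)ethanone F2. Dimethylformamide dimethyl acetal gives (E)-1-(3-bromo-6-hydroxy-2,5-dimethoxyphenyl)-3-(dimethylamino)prop-2-en-1-one F3. Iodine closes and iodinates it to 6-bromo-3-iodo-5,8-dimethoxy-4H-chromen-4-one F4. BCl3 at low temperature cleaves only the peri methoxy group and gives 6-bromo-5-hydroxy-3-iodo-8-methoxy-4H-chromen-4-one F5. Suzuki coupling with 13 at the more reactive C3–I bond (Pd(PPh3)4, Na2CO3) gives 6-bromo-5-hydroxy-8-methoxy-3-[7-(methoxymethoxy)-2,2-dimethyl-2H-chromen-6-yl]-4H-chromen-4-one F6. A B-alkyl Suzuki coupling of F6 (Pd(OAc)2, SPhos, K3PO4) with 4-(9-borabicyclo[3.3.1]nonan-9-yl)-2-methylbutan-2-ol F7, preformed from 2-methylbut-3-en-2-ol and 9-BBN, installs the side chain and gives 22.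

2. Step 11 (carbene formation). Electron transfer or conjugate addition of the strongly reducing chromate dianion to the pyranone may compete with acylation, and the first-formed acyl chromate may be O-acylated by a second molecule of 16. The fallback makes the acyl chromate from an organolithium and Cr(CO)6 instead. It sets out from comenic acid 2 and boronate 13 and comes back at 20. Thermal decarboxylation of 2 gives pyromeconic acid (3-hydroxy-4H-pyran-4-one) F8. Tf2O and pyridine give 4-oxo-4H-pyran-3-yl trifluoromethanesulfonate F9. Suzuki coupling with 13 gives 3-[7-(methoxymethoxy)-2,2-dimethyl-2H-chromen-6-yl]-4H-pyran-4-one F10. LiTMP at −78 °C should deprotonate the unhindered C6–H next to the ring oxygen, the other α-oxygen position being shielded by the twisted aryl group, to give the 6-lithio-3-aryl-4H-pyran-4-one F11. This is added to chromium hexacarbonyl 17 to give the lithium acyl chromate F12, and Me3OBF4 methylates it to 20.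

3. Step 13 (oxidative demethylation). The electron-rich chromene ring B may be over-oxidised, or the side-chain hydroxyl may capture the ring A phenoxonium ion at C6 as a spiro ether before water adds at C8. The fallback replaces the methyl ether by a benzylic ether that is cleaved at the benzylic carbon. It sets out from acyl chromate 19 and comes back at 23. Cation exchange with Me4NBr gives the isolable tetramethylammonium acyl chromate F13. Acetyl bromide at −40 °C gives the acetoxycarbene complex F14, which is not isolated. 4-Methoxybenzyl alcohol displaces acetate to give the (4-methoxybenzyloxy)carbene complex F15. Benzannulation with 21 as in step 12 gives 5-hydroxy-6-(3-hydroxy-3-methylbutyl)-8-(4-methoxybenzyloxy)-3-[7-(methoxymethoxy)-2,2-dimethyl-2H-chromen-6-yl]-4H-chromen-4-one F16. DDQ in wet CH2Cl2 removes the benzyl group by hydride abstraction and oxidises the freed hydroquinone to quinone 23.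

**Further compounds**

F1 | step 12 | 4-bromo-2,5-dimethoxyphenol | COc1cc(Br)c(OC)cc1O
F2 | step 12 | 1-(3-bromo-6-hydroxy-2,5-dimethoxyphenyl)ethanone | CC(=O)c1c(O)c(OC)cc(Br)c1OC
F3 | step 12 | (E)-1-(3-bromo-6-hydroxy-2,5-dimethoxyphenyl)-3-(dimethylamino)prop-2-en-1-one | CN(C)/C=C/C(=O)c1c(O)c(OC)cc(Br)c1OC
F4 | step 12 | 6-bromo-3-iodo-5,8-dimethoxy-4H-chromen-4-one | COc1cc(Br)c(OC)c2c(=O)c(I)coc12
F5 | step 12 | 6-bromo-5-hydroxy-3-iodo-8-methoxy-4H-chromen-4-one | COc1cc(Br)c(O)c2c(=O)c(I)coc12
F6 | step 12 | 6-bromo-5-hydroxy-8-methoxy-3-[7-(methoxymethoxy)-2,2-dimethyl-2H-chromen-6-yl]-4H-chromen-4-one | COc1cc(Br)c(O)c2c(=O)c(-c3cc4c(cc3OCOC)OC(C)(C)C=C4)coc12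
F7 | step 12 | 4-(9-borabicyclo[3.3.1]nonan-9-yl)-2-methylbutan-2-ol | CC(C)(O)CCB1C2CCCC1CCC2
F8 | step 11 | pyromeconic acid (3-hydroxy-4H-pyran-4-one) | O=c1ccocc1O
F9 | step 11 | 4-oxo-4H-pyran-3-yl trifluoromethanesulfonate | O=c1ccocc1OS(=O)(=O)C(F)(F)F
F10 | step 11 | 3-[7-(methoxymethoxy)-2,2-dimethyl-2H-chromen-6-yl]-4H-pyran-4-one | O=c1ccocc1-c1cc2C=CC(C)(C)Oc2cc1OCOC
F11 | step 11 | {5-[7-(methoxymethoxy)-2,2-dimethyl-2H-chromen-6-yl]-4-oxo-4H-pyran-2-yl}lithium | [Li]c1cc(=O)c(-c2cc3c(cc2OCOC)OC(C)(C)C=C3)co1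
F12 | step 11 | lithium pentacarbonyl[(5-aryl-4-oxo-4H-pyran-2-yl)oxidomethylidene]chromate | [Li+].[O-]C(=[Cr](=C=O)(=C=O)(=C=O)(=C=O)=C=O)c1cc(=O)c(-c2cc3c(cc2OCOC)OC(C)(C)C=C3)co1
F13 | step 13 | tetramethylammonium pentacarbonyl[(5-aryl-4-oxo-4H-pyran-2-yl)oxidomethylidene]chromate | C[N+](C)(C)C.[O-]C(=[Cr](=C=O)(=C=O)(=C=O)(=C=O)=C=O)c1cc(=O)c(-c2cc3c(cc2OCOC)OC(C)(C)C=C3)co1
F14 | step 13 | pentacarbonyl{acetoxy[5-(7-methoxymethoxy-2,2-dimethyl-2H-chromen-6-yl)-4-oxo-4H-pyran-2-yl]carbene}chromium | CC(=O)OC(=[Cr](=C=O)(=C=O)(=C=O)(=C=O)=C=O)c1cc(=O)c(-c2cc3c(cc2OCOC)OC(C)(C)C=C3)co1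
F15 | step 13 | pentacarbonyl{(4-methoxybenzyloxy)[5-(7-methoxymethoxy-2,2-dimethyl-2H-chromen-6-yl)-4-oxo-4H-pyran-2-yl]carbene}chromium | COc1ccc(COC(=[Cr](=C=O)(=C=O)(=C=O)(=C=O)=C=O)c2cc(=O)c(-c3cc4c(cc3OCOC)OC(C)(C)C=C4)co2)cc1
F16 | step 13 | 5-hydroxy-6-(3-hydroxy-3-methylbutyl)-8-(4-methoxybenzyloxy)-3-[7-(methoxymethoxy)-2,2-dimethyl-2H-chromen-6-yl]-4H-chromen-4-one | COc1ccc(COc2cc(CCC(C)(C)O)c(O)c3c(=O)c(-c4cc5c(cc4OCOC)OC(C)(C)C=C5)coc23)cc1
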